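**Assumption:** catalysts, ligands, the enzyme and simple reagents are not numbered (reagents that add atoms are given with SMILES in each step). Positions use geranylgeranyl numbering: C1 = ArCH2, C2 = ring CH, C3 = C(=CH2), C6 = CHBr, C7 = quaternary C, C10/C11 = epoxide, C14 = lactone carbinol, C15 = CMe2Br. The target is (2R,6S,7S,10S,11S,14S).

## Retrosynthetic overview

- Oxirane last: reagent-controlled Shi epoxidation of C10=C11 in the macrolactone, then phenol desilylation.
- Macrolactone: Shiina lactonization of a C14-OH/C15-Br bromohydrin seco-acid, made by HBr opening of a (14S)-epoxide whose stereocentre comes from a ketoreductase reduction of an achiral α-hydroxy ketone.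
- C9–C10 and ArCH2–C2 bonds: two sp3–sp2 Negishi couplings.
- Bromocyclohexane: C6–Br by Appel inversion of an axial alcohol; the ring, C2/C7 stereochemistry and exo-methylene come from a Shi-epoxide-initiated, allylsilane-terminated cyclization of an acyclic (2Z,6E)-dienoate.
- Ring order: cyclohexane → 15-membered lactone → oxirane.

## Route

**Step 1**
Reactants: 1 but-3-yn-1-ol
Product: 2 1-[(but-3-yn-1-yloxy)methyl]-4-methoxybenzene
Conditions: NaH, PMBCl, TBAI (cat.), THF/DMF, 0 °C → rt
Reagents that add atoms: 4-methoxybenzyl chloride, COc1ccc(CCl)cc1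
Why: Williamson etherification of the alkoxide; PMB survives the Lewis acid, hydride and organozinc steps and is later removed oxidatively without touching the aryl silyl ether.

**Step 2**
Reactants: 2 PMB ether of butynol
Product: 3 (E)-5-[(4-methoxybenzyl)oxy]-3-methylpent-2-en-1-ol
Conditions: AlMe3, Cp2ZrCl2 (cat.), CH2Cl2, rt; then n-BuLi, (CH2O)n, THF, −78 °C → rt
Reagents that add atoms: trimethylaluminium, C[Al](C)C; paraformaldehyde, C=O
Why: Negishi Zr-catalysed syn-carboalumination puts Me on the internal carbon cis to Al, and formaldehyde trapping with retention gives only the E-olefin, whose geometry later decides Me-axial/chain-equatorial at C7.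

**Step 3**
Reactants: 3 allylic alcohol
Product: 4 (E)-1-{[(5-bromo-3-methylpent-3-en-1-yl)oxy]methyl}-4-methoxybenzene
Conditions: CBr4, PPh3, CH2Cl2, 0 °C
Reagents that add atoms: carbon tetrabromide, BrC(Br)(Br)Br
Why: Appel bromination of a primary allylic alcohol proceeds without allylic transposition or E/Z erosion.

**Step 4**
Reactants: 4 allylic bromide; 5 methyl acetoacetate
Product: 6 methyl (E)-9-[(4-methoxybenzyl)oxy]-7-methyl-3-oxonon-6-enoate
Conditions: 5, NaH then n-BuLi, THF, 0 °C; then 4, 0 °C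
Reagents that add atoms: none
Why: β-Keto ester dianion (Huckin–Weiler) alkylation occurs only at the γ-carbon with a reactive allylic bromide, assembling C1–C9.

**Step 5**
Reactants: 6 β-keto ester
Product: 7 methyl (2Z,6E)-3-[(diethoxyphosphoryl)oxy]-9-[(4-methoxybenzyl)oxy]-7-methylnona-2,6-dienoate
Conditions: NaH, ClP(O)(OEt)2, Et2O, 0 °C
Reagents that add atoms: diethyl chlorophosphate, CCOP(=O)(Cl)OCC
Why: O-phosphorylation of the sodium-chelated enolate gives the Z-enol phosphate (phosphate cis to the ester).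

**Step 6**
Reactants: 7 Z-enol phosphate
Product: 8 methyl (2Z,6E)-9-[(4-methoxybenzyl)oxy]-7-methyl-3-[(trimethylsilyl)methyl]nona-2,6-dienoate
Conditions: Me3SiCH2MgCl, Ni(acac)2 (cat.), THF, rt
Reagents that add atoms: (trimethylsilyl)methylmagnesium chloride, C[Si](C)(C)C[Mg]Cl
Why: Ni-catalysed Kumada-type coupling of the enol phosphate proceeds with retention, giving the Z-allylsilane (CH2SiMe3 cis to the ester) needed for an equatorial C1 in the cyclization.

**Step 7**
Reactants: 8 dienoate allylsilane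
Product: 9 methyl (Z)-5-[(2S,3S)-3-{2-[(4-methoxybenzyl)oxy]ethyl}-3-methyloxiran-2-yl]-3-[(trimethylsilyl)methyl]pent-2-enoate
Conditions: ent-Shi ketone (L-fructose-derived, 30 mol%), Oxone, K2CO3, Bu4NHSO4, MeCN/DMM/aq. buffer pH 10.5, 0 °C
Reagents that add atoms: Oxone (potassium peroxymonosulfate), [K+].[O-]S(=O)(=O)OO
Why: Shi asymmetric epoxidation sets the first stereocentres (6S,7S; the D-fructose ketone gives R,R), and the electrophilic dioxirane takes the electron-rich C6=C7 olefin and leaves the conjugated enoate alone.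

**Step 8**
Reactants: 9 epoxy allylsilane
Product: 10 methyl (1R,2S,3S)-3-hydroxy-2-{2-[(4-methoxybenzyl)oxy]ethyl}-2-methyl-6-methylidenecyclohexane-1-carboxylate
Conditions: BF3·OEt2, CH2Cl2, −78 °C
Reagents that add atoms: none
Why: Epoxide-initiated cation–olefin cyclization with allylsilane termination: C2 attacks C7 anti to the C–O bond through a chair, so the E-epoxide gives Me axial/chain equatorial/OH equatorial, the Z-allylsilane gives the ester equatorial (C2 R), and loss of Me3Si gives only the exocyclic methylene.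

**Step 9**
Reactants: 10 equatorial hydroxy ester
Product: 11 methyl (1R,2S)-2-{2-[(4-methoxybenzyl)oxy]ethyl}-2-methyl-6-methylidene-3-oxocyclohexane-1-carboxylate
Conditions: Dess–Martin periodinane, NaHCO3, CH2Cl2, rt
Reagents that add atoms: none
Why: Neutral Dess–Martin oxidation removes the C6 carbinol (which has the wrong configuration for an SN2 bromination) without epimerizing C2 or moving the β,γ-olefin.

**Step 10**
Reactants: 11 keto ester
Product: 12 methyl (1R,2S,3R)-3-hydroxy-2-{2-[(4-methoxybenzyl)oxy]ethyl}-2-methyl-6-methylidenecyclohexane-1-carboxylate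
Conditions: L-Selectride, THF, −78 °C
Reagents that add atoms: none
Why: The bulky hydride attacks the α,α-disubstituted cyclohexanone equatorially (as with 4,4-dimethyl-3-keto terpenoids), giving the axial (6R) alcohol; the ester is untouched at −78 °C.

**Step 11**
Reactants: 12 axial alcohol
Product: 13 methyl (1R,2S,3S)-3-bromo-2-{2-[(4-methoxybenzyl)oxy]ethyl}-2-methyl-6-methylidenecyclohexane-1-carboxylate
Conditions: CBr4, PPh3, CH2Cl2, 0 → 40 °C
Reagents that add atoms: carbon tetrabromide, BrC(Br)(Br)Br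
Why: Appel reaction; bromide displaces the axial oxyphosphonium with inversion to give the equatorial (6S) bromide, cis to the C7 methyl as in the target.

**Step 12**
Reactants: 13 bromo ester
Product: 14 [(1R,2S,3S)-3-bromo-2-{2-[(4-methoxybenzyl)oxy]ethyl}-2-methyl-6-methylidenecyclohexyl]methanol
Conditions: DIBAL-H, CH2Cl2, −78 → 0 °C
Reagents that add atoms: none
Why: DIBAL reduces the ester to the C1 primary alcohol without affecting the hindered secondary bromide, which fixes the C2 stereocentre against epimerization.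

**Step 13**
Reactants: 14 primary alcohol
Product: 15 (1S,2S,3R)-1-bromo-3-(iodomethyl)-2-{2-[(4-methoxybenzyl)oxy]ethyl}-2-methyl-4-methylidenecyclohexane
Conditions: I2, PPh3, imidazole, CH2Cl2, 0 °C → rt
Reagents that add atoms: iodine, II
Why: Appel-type iodination of the primary alcohol; with Br cis to the CH2 group no transannular ether can form.

**Step 14**
Reactants: 16 methyl 4-hydroxy-3-iodobenzoate
Product: 17 methyl 3-iodo-4-[(triisopropylsilyl)oxy]benzoate
Conditions: TIPSCl, imidazole, DMF, rt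
Reagents that add atoms: triisopropylsilyl chloride, CC(C)[Si](Cl)(C(C)C)C(C)C
Why: Phenol silylation; the aryl TIPS ether tolerates the organozinc, DDQ, HBr and acylation steps and is removed last with buffered fluoride.

**Step 15**
Reactants: 15 primary iodide; 17 aryl iodide
Product: 18 methyl 3-{[(1R,2S,3S)-3-bromo-2-{2-[(4-methoxybenzyl)oxy]ethyl}-2-methyl-6-methylidenecyclohexyl]methyl}-4-[(triisopropylsilyl)oxy]benzoate
Conditions: 15, Zn dust (TMSCl/BrCH2CH2Br-activated), LiCl, THF, 25–35 °C; then 17, Pd(OAc)2/SPhos (cat.), THF, rt → 40 °C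
Reagents that add atoms: none
Why: Zinc inserts into the primary C–I bond much faster than into the hindered secondary C–Br bond, and sp3–sp2 Negishi coupling with a bulky biarylphosphine outpaces β-hydride elimination and tolerates the ester.

**Step 16**
Reactants: 18 PMB ether
Product: 19 methyl 3-{[(1R,2S,3S)-3-bromo-2-(2-hydroxyethyl)-2-methyl-6-methylidenecyclohexyl]methyl}-4-[(triisopropylsilyl)oxy]benzoate
Conditions: DDQ, CH2Cl2/pH 7 buffer (10:1), 0 °C → rt
Reagents that add atoms: none
Why: Oxidative PMB cleavage is orthogonal to the aryl silyl ether, ester, bromide and exo-methylene.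

**Step 17**
Reactants: 19 primary alcohol
Product: 20 methyl 3-{[(1R,2S,3S)-3-bromo-2-(2-iodoethyl)-2-methyl-6-methylidenecyclohexyl]methyl}-4-[(triisopropylsilyl)oxy]benzoate
Conditions: I2, PPh3, imidazole, CH2Cl2, 0 °C → rt
Reagents that add atoms: iodine, II
Why: Appel-type iodination gives the C9 iodide needed for the second organozinc.

**Step 18**
Reactants: 21 prop-2-yn-1-ol
Product: 22 (E)-3-iodo-2-methylprop-2-en-1-ol
Conditions: AlMe3 (3 equiv), Cp2ZrCl2 (cat.), CH2Cl2, 0 °C → rt; then I2, THF, −30 °C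
Reagents that add atoms: trimethylaluminium, C[Al](C)C; iodine, II
Why: Negishi syn-carboalumination then iodinolysis with retention gives the E-vinyl iodide that becomes C10=C11 with the correct geometry.

**Step 19**
Reactants: 22 iodo allylic alcohol
Product: 23 (E)-3-bromo-1-iodo-2-methylprop-1-ene
Conditions: CBr4, PPh3, CH2Cl2, 0 °C
Reagents that add atoms: carbon tetrabromide, BrC(Br)(Br)Br
Why: Appel bromination of the primary allylic alcohol; the vinyl iodide is inert.

**Step 20**
Reactants: 23 allylic bromide; 24 3-hydroxy-3-methylbutan-2-one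
Product: 25 (E)-2-hydroxy-7-iodo-2,6-dimethylhept-6-en-3-one
Conditions: 24, LDA (2.2 equiv), THF, −78 °C; then 23, −78 → −20 °C
Reagents that add atoms: none
Why: The alkoxide/enolate dianion can only enolize toward the methyl group, so C-alkylation with the allylic bromide forms the C12–C13 bond regiospecifically.

**Step 21**
Reactants: 25 α-hydroxy ketone
Product: 26 (3R,6E)-7-iodo-2,6-dimethylhept-6-ene-2,3-diol
Conditions: (R)-selective (anti-Prelog) ketoreductase (KRED), NADP+ (cat.), i-PrOH, phosphate buffer pH 7/DMSO, 30 °C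
Reagents that add atoms: none
Why: Ketoreductase-catalysed asymmetric reduction of the achiral ketone sets the C14 stereocentre (R here) by enzyme-controlled hydride delivery from NADPH, and the neutral aqueous conditions leave the vinyl iodide intact.

**Step 22**
Reactants: 26 (R)-diol
Product: 27 (3S)-3-[(4E)-5-iodo-4-methylpent-4-en-1-yl]-2,2-dimethyloxirane
Conditions: MsCl, Et3N, CH2Cl2, −10 °C; then K2CO3, MeOH, rt
Reagents that add atoms: none
Why: Only the secondary OH is mesylated, and the tertiary alkoxide closes the epoxide by intramolecular SN2 with inversion at C14 (R → S).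

**Step 23**
Reactants: 20 primary iodide; 27 epoxy vinyl iodide
Product: 28 methyl 3-{[(1R,2S,3S)-3-bromo-2-{(3E)-6-[(2S)-3,3-dimethyloxiran-2-yl]-4-methylhex-3-en-1-yl}-2-methyl-6-methylidenecyclohexyl]methyl}-4-[(triisopropylsilyl)oxy]benzoate
Conditions: 20, Zn dust (activated), LiCl, THF, 30 °C; then 27, Pd(PPh3)4 (cat.), THF, rt
Reagents that add atoms: none
Why: Negishi alkylzinc–alkenyl iodide coupling forms C9–C10 with complete retention of E geometry under conditions mild enough for the epoxide, ester and secondary bromide.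

**Step 24**
Reactants: 28 methyl ester
Product: 29 the corresponding benzoic acid (as 28, with CO2H in place of CO2Me)
Conditions: Me3SnOH, 1,2-dichloroethane, 70 °C; pH 5 buffer work-up
Reagents that add atoms: trimethyltin hydroxide, C[Sn](C)(C)O (supplies the carboxyl OH oxygen)
Why: Near-neutral tin-hydroxide ester hydrolysis frees the acid without the hydroxide that would strip the aryl silyl ether, and leaves the epoxide and bromide intact.

**Step 25**
Reactants: 29 epoxy acid
Product: 30 3-{[(1R,2S,3S)-3-bromo-2-[(3E,7S)-8-bromo-7-hydroxy-4,8-dimethylnon-3-en-1-yl]-2-methyl-6-methylidenecyclohexyl]methyl}-4-[(triisopropylsilyl)oxy]benzoic acid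
Conditions: 48% aq. HBr (1.5 equiv), THF, −20 °C, 15 min
Reagents that add atoms: hydrogen bromide, Br
Why: Acid-mediated opening of the trisubstituted epoxide puts bromide on the tertiary carbon (C15) and leaves the C14–O bond, and so (14S), untouched; the protonated epoxide reacts far faster than the olefins at −20 °C.

**Step 26**
Reactants: 30 bromohydrin seco-acid
Product: 31 15-membered macrolactone, (2R,6S,7S,10E,14S): the target skeleton with the C10=C11 E-olefin in place of the epoxide and the phenol as its TIPS ether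
Conditions: MNBA, DMAP, CH2Cl2 (2 mM), rt, slow addition
Reagents that add atoms: none
Why: Shiina macrolactonization acylates the only free hydroxyl (C14) with retention under mild conditions, so the tertiary bromide is neither eliminated nor re-closed to the epoxide.

**Step 27**
Reactants: 31 macrolactone olefin
Product: 32 (2R,6S,7S,10S,11S,14S)-macrolactone 10,11-epoxide, TIPS ether
Conditions: ent-Shi ketone (30–50 mol%), Oxone, K2CO3, Bu4NHSO4, MeCN/DMM/aq. buffer pH 10.5, 0 °C
Reagents that add atoms: Oxone (potassium peroxymonosulfate), [K+].[O-]S(=O)(=O)OO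
Why: Shi epoxidation with the same catalyst and facial sense as step 7 gives the (10S,11S)-epoxide under reagent control, and the dioxirane prefers the trisubstituted olefin over the hindered 1,1-disubstituted exo-methylene.

**Step 28**
Reactants: 32 TIPS ether
Product: 33 bromophycolide S
Conditions: TBAF, AcOH (1:1), THF, 0 °C
Reagents that add atoms: none
Why: Buffered fluoride cleaves the aryl silyl ether within minutes and is too mild to open the epoxide, eliminate the tertiary bromide or cleave the lactone.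

## Compound list

1 | but-3-yn-1-ol | C#CCCO | starting material
2 | 1-[(but-3-yn-1-yloxy)methyl]-4-methoxybenzene | C#CCCOCc1ccc(OC)cc1 | intermediate
3 | (E)-5-[(4-methoxybenzyl)oxy]-3-methylpent-2-en-1-ol | OC/C=C(\C)CCOCc1ccc(OC)cc1 | intermediate
4 | (E)-1-{[(5-bromo-3-methylpent-3-en-1-yl)oxy]methyl}-4-methoxybenzene | BrC/C=C(\C)CCOCc1ccc(OC)cc1 | intermediate
5 | methyl acetoacetate | COC(=O)CC(C)=O | starting material
6 | methyl (E)-9-[(4-methoxybenzyl)oxy]-7-methyl-3-oxonon-6-enoate | COC(=O)CC(=O)CC/C=C(\C)CCOCc1ccc(OC)cc1 | intermediate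
7 | methyl (2Z,6E)-3-[(diethoxyphosphoryl)oxy]-9-[(4-methoxybenzyl)oxy]-7-methylnona-2,6-dienoate | COC(=O)/C=C(\OP(=O)(OCC)OCC)CC/C=C(\C)CCOCc1ccc(OC)cc1 | intermediate
8 | methyl (2Z,6E)-9-[(4-methoxybenzyl)oxy]-7-methyl-3-[(trimethylsilyl)methyl]nona-2,6-dienoate | COC(=O)/C=C(\C[Si](C)(C)C)CC/C=C(\C)CCOCc1ccc(OC)cc1 | intermediate
9 | methyl (Z)-5-[(2S,3S)-3-{2-[(4-methoxybenzyl)oxy]ethyl}-3-methyloxiran-2-yl]-3-[(trimethylsilyl)methyl]pent-2-enoate | COC(=O)/C=C(\C[Si](C)(C)C)CC[C@@H]1O[C@@]1(C)CCOCc1ccc(OC)cc1 | intermediate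
10 | methyl (1R,2S,3S)-3-hydroxy-2-{2-[(4-methoxybenzyl)oxy]ethyl}-2-methyl-6-methylidenecyclohexane-1-carboxylate | C=C1CC[C@H](O)[C@@](C)(CCOCc2ccc(OC)cc2)[C@@H]1C(=O)OC | intermediate
11 | methyl (1R,2S)-2-{2-[(4-methoxybenzyl)oxy]ethyl}-2-methyl-6-methylidene-3-oxocyclohexane-1-carboxylate | C=C1CCC(=O)[C@@](C)(CCOCc2ccc(OC)cc2)[C@@H]1C(=O)OC | intermediate
12 | methyl (1R,2S,3R)-3-hydroxy-2-{2-[(4-methoxybenzyl)oxy]ethyl}-2-methyl-6-methylidenecyclohexane-1-carboxylate | C=C1CC[C@@H](O)[C@@](C)(CCOCc2ccc(OC)cc2)[C@@H]1C(=O)OC | intermediate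
13 | methyl (1R,2S,3S)-3-bromo-2-{2-[(4-methoxybenzyl)oxy]ethyl}-2-methyl-6-methylidenecyclohexane-1-carboxylate | C=C1CC[C@H](Br)[C@@](C)(CCOCc2ccc(OC)cc2)[C@@H]1C(=O)OC | intermediate
14 | [(1R,2S,3S)-3-bromo-2-{2-[(4-methoxybenzyl)oxy]ethyl}-2-methyl-6-methylidenecyclohexyl]methanol | C=C1CC[C@H](Br)[C@@](C)(CCOCc2ccc(OC)cc2)[C@@H]1CO | intermediate
15 | (1S,2S,3R)-1-bromo-3-(iodomethyl)-2-{2-[(4-methoxybenzyl)oxy]ethyl}-2-methyl-4-methylidenecyclohexane | C=C1CC[C@H](Br)[C@@](C)(CCOCc2ccc(OC)cc2)[C@@H]1CI | intermediate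
16 | methyl 4-hydroxy-3-iodobenzoate | COC(=O)c1ccc(O)c(I)c1 | starting material
17 | methyl 3-iodo-4-[(triisopropylsilyl)oxy]benzoate | COC(=O)c1ccc(O[Si](C(C)C)(C(C)C)C(C)C)c(I)c1 | intermediate
18 | methyl 3-{[(1R,2S,3S)-3-bromo-2-{2-[(4-methoxybenzyl)oxy]ethyl}-2-methyl-6-methylidenecyclohexyl]methyl}-4-[(triisopropylsilyl)oxy]benzoate | C=C1CC[C@H](Br)[C@@](C)(CCOCc2ccc(OC)cc2)[C@@H]1Cc1cc(C(=O)OC)ccc1O[Si](C(C)C)(C(C)C)C(C)C | intermediate
19 | methyl 3-{[(1R,2S,3S)-3-bromo-2-(2-hydroxyethyl)-2-methyl-6-methylidenecyclohexyl]methyl}-4-[(triisopropylsilyl)oxy]benzoate | C=C1CC[C@H](Br)[C@@](C)(CCO)[C@@H]1Cc1cc(C(=O)OC)ccc1O[Si](C(C)C)(C(C)C)C(C)C | intermediate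
20 | methyl 3-{[(1R,2S,3S)-3-bromo-2-(2-iodoethyl)-2-methyl-6-methylidenecyclohexyl]methyl}-4-[(triisopropylsilyl)oxy]benzoate | C=C1CC[C@H](Br)[C@@](C)(CCI)[C@@H]1Cc1cc(C(=O)OC)ccc1O[Si](C(C)C)(C(C)C)C(C)C | intermediate
21 | prop-2-yn-1-ol | C#CCO | starting material
22 | (E)-3-iodo-2-methylprop-2-en-1-ol | OC/C(C)=C/I | intermediate
23 | (E)-3-bromo-1-iodo-2-methylprop-1-ene | BrC/C(C)=C/I | intermediate
24 | 3-hydroxy-3-methylbutan-2-one | CC(=O)C(C)(C)O | starting material
25 | (E)-2-hydroxy-7-iodo-2,6-dimethylhept-6-en-3-one | CC(C)(O)C(=O)CC/C(C)=C/I | intermediate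
26 | (3R,6E)-7-iodo-2,6-dimethylhept-6-ene-2,3-diol | CC(C)(O)[C@H](O)CC/C(C)=C/I | intermediate
27 | (3S)-3-[(4E)-5-iodo-4-methylpent-4-en-1-yl]-2,2-dimethyloxirane | CC1(C)O[C@H]1CC/C(C)=C/I | intermediate
28 | methyl 3-{[(1R,2S,3S)-3-bromo-2-{(3E)-6-[(2S)-3,3-dimethyloxiran-2-yl]-4-methylhex-3-en-1-yl}-2-methyl-6-methylidenecyclohexyl]methyl}-4-[(triisopropylsilyl)oxy]benzoate | C=C1CC[C@H](Br)[C@@](C)(CC/C=C(\C)CC[C@@H]2OC2(C)C)[C@@H]1Cc1cc(C(=O)OC)ccc1O[Si](C(C)C)(C(C)C)C(C)C | intermediate
29 | 3-{[(1R,2S,3S)-3-bromo-2-{(3E)-6-[(2S)-3,3-dimethyloxiran-2-yl]-4-methylhex-3-en-1-yl}-2-methyl-6-methylidenecyclohexyl]methyl}-4-[(triisopropylsilyl)oxy]benzoic acid | C=C1CC[C@H](Br)[C@@](C)(CC/C=C(\C)CC[C@@H]2OC2(C)C)[C@@H]1Cc1cc(C(=O)O)ccc1O[Si](C(C)C)(C(C)C)C(C)C | intermediate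
30 | 3-{[(1R,2S,3S)-3-bromo-2-[(3E,7S)-8-bromo-7-hydroxy-4,8-dimethylnon-3-en-1-yl]-2-methyl-6-methylidenecyclohexyl]methyl}-4-[(triisopropylsilyl)oxy]benzoic acid | C=C1CC[C@H](Br)[C@@](C)(CC/C=C(\C)CC[C@H](O)C(C)(C)Br)[C@@H]1Cc1cc(C(=O)O)ccc1O[Si](C(C)C)(C(C)C)C(C)C | intermediate
31 | (2R,6S,7S,10E,14S)-macrolactone, C10=C11 olefin, phenol TIPS ether | C=C1CC[C@H](Br)[C@@]2(C)CC/C=C(\C)CC[C@@H](C(C)(C)Br)OC(=O)c3ccc(O[Si](C(C)C)(C(C)C)C(C)C)c(c3)C[C@H]12 | intermediate
32 | (2R,6S,7S,10S,11S,14S)-macrolactone 10,11-epoxide, phenol TIPS ether | C=C1CC[C@H](Br)[C@@]2(C)CC[C@@H]3O[C@@]3(C)CC[C@@H](C(C)(C)Br)OC(=O)c3ccc(O[Si](C(C)C)(C(C)C)C(C)C)c(c3)C[C@H]12 | intermediate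
33 | bromophycolide S | C=C1CC[C@H](Br)[C@@]2(C)CC[C@@H]3O[C@@]3(C)CC[C@@H](C(C)(C)Br)OC(=O)c3ccc(O)c(c3)C[C@H]12 | target

## Summary

Total steps: 28. Longest linear sequence: 22 (steps 1–13, 15–17, 23–28).

Three steps most likely to fail, each with a fallback that changes the approach:

1. **Step 11, Appel inversion at the neopentyl axial C6–OH** (E2 to the C5=C6 olefin and Wagner–Meerwein shifts compete). Fallback: make the C–Br bond before ring closure. Epoxidize 8 with the D-fructose Shi ketone to the (6R,7R)-epoxide, open it at C6 with bromide (Li2NiBr4, inversion) to the C6-bromo/C7-hydroxy bromohydrin, and ionize the tertiary alcohol so a stereodefined bromonium ion triggers the allylsilane cyclization. This gives 13 directly and removes steps 9–11.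

2. **Step 26, macrolactonization of the hindered, base-sensitive bromohydrin** (re-closure to the epoxide or HBr elimination under DMAP). Fallback: lactonize before the bromide exists. Carry the 14,15-diol of the (S)-series (Prelog-selective ketoreductase, acetonide through step 23), close the ring on the secondary OH of the free diol by Shiina lactonization, then convert the tertiary C15–OH to the bromide with anchimeric assistance from the benzoate (TMSBr via the 2-aryl-dioxolanylium ion, retention at C14) before the final epoxidation.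

3. **Step 8, epoxy-allylsilane cyclization** (the conjugated allylsilane is a weak nucleophile; hydride-shift ketone or boat-derived C2 epimer are possible). Fallback: change the terminator. Shi-epoxidize β-keto ester 6 and cyclize with SnCl4 (β-keto ester-terminated epoxy-olefin cyclization) to the C3-keto/C2-ester cyclohexane, equilibrate C2 to the equatorial ester, then install the exo-methylene by Lombardo–Takai methylenation of the C3 ketone and rejoin the route at step 9.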